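**Retrosynthetic overview**

1. Target 25 ← end-game on the ent-labdane core: 18-OAc and free 6-OH from diol 23; the C13(16),C14 diene from the C13 methyl ketone by Shapiro/Negishi vinylation.
2. Key disconnection: C4–C5 and C9–C10 (rings A and B of the trans-decalin) and C8–O are cut together. Forward, one epoxide-initiated cation–olefin bicyclisation of the acyclic epoxy dienone 15 sets C4, C5, C8, C9 and C10 (both quaternary carbons and the tertiary carbinol). It is steered by the single carbinol stereocentre C6 (the later equatorial 6-OH, 1,3 to the 8-OH) and by the (S)-oxirane, whose oxygen ends on C18 at quaternary C4.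
3. 15 ← C9–C11 (1,4-addition to methyl vinyl ketone), C8–C17 (methylalumination of an alkyne), C6–C7 (asymmetric propargylation of an enal); oxirane from Sharpless epoxidation and reductive opening of 8-hydroxygeranyl acetate.
4. Ring order: no ring before step 11; ring A (C1–C5, C10), ring B (C5–C10) and a transient dihydropyran (O–C8…C13) close in that one step; the pyran is reopened in step 12.

Key step: step 11

Remark: labdane numbering (C1–C20) is used for all intermediates; the target is read as the 18-acetate of an ent-labdane triol, (4S,5S,6R,8S,9S,10R). Assumption: in step 6 the (R)-phosphoric acid is taken to give the (R)-carbinol, as it does with aryl and alkenyl aldehydes; if the sense is opposite, its antipode is used.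

**Route**

Step 1
Reactants: 1 geranyl acetate
Product: 2 (2E,6E)-8-hydroxy-3,7-dimethylocta-2,6-dien-1-yl acetate
Conditions: SeO2 (cat.), t-BuOOH, salicylic acid (cat.), CH2Cl2, 23 °C
Reagents that add atoms: tert-butyl hydroperoxide, CC(C)(C)OO
Why: The SeO2-catalysed allylic oxidation (ene reaction, then [2,3]-shift) attacks the electron-rich terminal alkene rather than the acetate-deactivated C2=C3 alkene and hydroxylates its (E)-methyl group, which places the later C18 oxygen with (E)-geometry.

Step 2
Reactants: 2 (2E,6E)-8-hydroxy-3,7-dimethylocta-2,6-dien-1-yl acetate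
Product: 3 (2E)-5-[(2R,3R)-3-(hydroxymethyl)-3-methyloxiran-2-yl]-3-methylpent-2-en-1-yl acetate
Conditions: Ti(OiPr)4 (cat.), D-(−)-diethyl tartrate (cat.), t-BuOOH, 4 Å MS, CH2Cl2, −20 °C
Reagents that add atoms: tert-butyl hydroperoxide, CC(C)(C)OO
Why: The Katsuki–Sharpless asymmetric epoxidation acts only on the free allylic alcohol and, with D-(−)-tartrate, should deliver oxygen to the face that gives the (2R,3R)-oxirane, which sets the configuration of the later C4.

Step 3
Reactants: 3 (2E)-5-[(2R,3R)-3-(hydroxymethyl)-3-methyloxiran-2-yl]-3-methylpent-2-en-1-yl acetate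
Product: 4 (2E,7S)-3,7-dimethyloct-2-ene-1,7,8-triol
Conditions: LiAlH4, THF, 0 → 23 °C; Rochelle-salt work-up
Reagents that add atoms: none
Why: Hydride opens the 2,3-epoxy alcohol at the less substituted oxirane carbon (SN2) and cleaves the acetate, so the C–O bond of the quaternary carbon is untouched and C4 keeps its configuration (now S by priority change).

Step 4
Reactants: 4 (2E,7S)-3,7-dimethyloct-2-ene-1,7,8-triol
Product: 5 (2E)-3-methyl-6-[(4S)-2,2,4-trimethyl-1,3-dioxolan-4-yl]hex-2-en-1-ol
Conditions: 2,2-dimethoxypropane, PPTS (cat.), acetone, 0 °C; brief aqueous work-up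
Reagents that add atoms: 2,2-dimethoxypropane, COC(C)(C)OC
Why: Acid-catalysed transketalisation forms the five-membered dioxolane on the 1,2-diol selectively, and any mixed ketal on the isolated allylic alcohol is lost on aqueous work-up.

Step 5
Reactants: 5 (2E)-3-methyl-6-[(4S)-2,2,4-trimethyl-1,3-dioxolan-4-yl]hex-2-en-1-ol
Product: 6 (2E)-3-methyl-6-[(4S)-2,2,4-trimethyl-1,3-dioxolan-4-yl]hex-2-enal
Conditions: MnO2, CH2Cl2, 23 °C
Reagents that add atoms: none
Why: MnO2 oxidises only the allylic alcohol to the enal and should leave the acetonide and the (E)-alkene geometry intact.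

Step 6
Reactants: 6 (2E)-3-methyl-6-[(4S)-2,2,4-trimethyl-1,3-dioxolan-4-yl]hex-2-enal; 7 allenylboronic acid pinacol ester
Product: 8 (4R,5E)-6-methyl-9-[(4S)-2,2,4-trimethyl-1,3-dioxolan-4-yl]non-5-en-1-yn-4-ol
Conditions: (R)-TRIP phosphoric acid (10 mol %), 4 Å MS, toluene, −20 °C; aqueous work-up
Reagents that add atoms: none
Why: Chiral phosphoric acid-catalysed propargylboration (SE2′ transfer from the allenylboronate through a six-membered chair transition state held by the catalyst) adds 1,2 to the enal and sets the (R)-carbinol of the later C6 under catalyst control.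

Step 7
Reactants: 8 (4R,5E)-6-methyl-9-[(4S)-2,2,4-trimethyl-1,3-dioxolan-4-yl]non-5-en-1-yn-4-ol
Product: 9 tert-butyldimethylsilyl ether of 8
Conditions: TBSCl, imidazole, DMF, 23 °C
Reagents that add atoms: tert-butyldimethylsilyl chloride, CC(C)(C)[Si](C)(C)Cl
Why: Standard silylation of the secondary alcohol gives an ether that is inert to the organoaluminium step and later serves as the bulky, non-participating equatorial group in the cyclisation.

Step 8
Reactants: 9 tert-butyldimethylsilyl ether of 8; 10 methyl vinyl ketone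
Product: 12 (5E,8R,9E)-8-(tert-butyldimethylsilyloxy)-6,10-dimethyl-13-[(4S)-2,2,4-trimethyl-1,3-dioxolan-4-yl]trideca-5,9-dien-2-one, via alkenylalane 11 (not isolated)
Conditions: AlMe3, Cp2ZrCl2 (cat.), H2O (1 equiv), CH2Cl2, −20 °C; then THF, CuBr·SMe2 (cat.), 10, −30 → 0 °C; aqueous Rochelle salt
Reagents that add atoms: trimethylaluminium, C[Al](C)C
Why: The Zr-catalysed Negishi carboalumination adds Me–Al syn across the terminal alkyne with methyl on the internal carbon, and the (E)-alkenylalane is then transferred with retention in a Cu-catalysed conjugate addition to the enone, which fixes the (E)-C8=C9 alkene and installs the ketone terminator.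

Step 9
Reactants: 12 (5E,8R,9E)-8-(tert-butyldimethylsilyloxy)-6,10-dimethyl-13-[(4S)-2,2,4-trimethyl-1,3-dioxolan-4-yl]trideca-5,9-dien-2-one
Product: 13 (5E,8R,9E,14S)-8-(tert-butyldimethylsilyloxy)-14,15-dihydroxy-6,10,14-trimethylpentadeca-5,9-dien-2-one
Conditions: AcOH/THF/H2O (3:1:1), 35 °C
Reagents that add atoms: none
Why: Mild aqueous acid should hydrolyse the dioxolane much faster than it cleaves the secondary TBS ether.

Step 10
Reactants: 13 (5E,8R,9E,14S)-8-(tert-butyldimethylsilyloxy)-14,15-dihydroxy-6,10,14-trimethylpentadeca-5,9-dien-2-one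
Product: 15 (5E,8R,9E)-8-(tert-butyldimethylsilyloxy)-6,10-dimethyl-13-[(2S)-2-methyloxiran-2-yl]trideca-5,9-dien-2-one, via monotosylate 14 (not isolated)
Conditions: TsCl, Et3N, Bu2SnO (cat.), CH2Cl2, 0 °C; then K2CO3, MeOH, 23 °C
Reagents that add atoms: none
Why: Tin-catalysed sulfonylation is selective for the primary hydroxyl of the 1,2-diol, and the tertiary alkoxide then closes the oxirane by intramolecular Williamson displacement (3-exo-tet) with the C4–O bond intact, so the (S)-configuration is retained.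

Step 11
Reactants: 15 (5E,8R,9E)-8-(tert-butyldimethylsilyloxy)-6,10-dimethyl-13-[(2S)-2-methyloxiran-2-yl]trideca-5,9-dien-2-one
Product: 16 (4S,5S,6R,8S,9S,10R)-6-(tert-butyldimethylsilyloxy)-8,13-epoxy-14,15-dinorlabd-12-en-18-ol (tricyclic enol ether, ent-labdane series)
Conditions: MeAlCl2 (3 equiv), CH2Cl2, −78 °C; Et3N, then aqueous NaHCO3
Reagents that add atoms: none
Why: MeAlCl2 activates the 2,2-disubstituted oxirane and the C4–O bond breaks with backside participation of the (E)-C5=C10 alkene (inversion at C4, the oxygen leaving on C18); the C10 cation is taken by C9 of the (E)-C8=C9 alkene, the C8 cation by the ketone oxygen, and loss of H-12 from the oxocarbenium ion gives the enol ether. The closest known reactions are Lewis acid-promoted epoxide-initiated polyene cyclisations of the oxidosqualene type, the ketone-oxygen-terminated cyclisation of farnesylacetone-type polyenes to sclareol-oxide-type ethers, and steroid-forming polyene cyclisations steered by one oxygen-bearing stereocentre on the tether. Ring A closes 6-endo at the alkene through C4–C5 and ring B 6-endo through C9–C10, both as chairs, and the pyran closes by capture of the C8 cation by oxygen in a six-membered oxocarbenium ring. C4 is set by the (S)-oxirane through inversion (CH2O equatorial, CH3 axial), C5/C10 trans by anti addition across the first E alkene, and C9 (side chain equatorial) and C8 (O equatorial, CH3 axial) by anti addition across the second E alkene. The absolute sense of all five comes from C6: its OTBS group must sit equatorial on the nascent ring B with H-6 eclipsing the C10 methyl (A1,3 strain) and C7 anti to the forming C4–C5 bond. The step needs oxirane opening by the alkene to be faster than the 1,2-hydride shift to the C18 aldehyde and than ionisation of the allylic silyl ether; the pre-organised chair, the low temperature and the proton-scavenging methylaluminium reagent are meant to secure this.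

Step 12
Reactants: 16 tricyclic enol ether; 17 2,4,6-triisopropylbenzenesulfonyl hydrazide
Product: 19 (E)-2,4,6-triisopropylbenzenesulfonylhydrazone of (4S,5S,6R,8S,9S,10R)-6-(tert-butyldimethylsilyloxy)-8,18-dihydroxy-14,15-dinorlabdan-13-one, via hydroxy ketone 18 (not isolated)
Conditions: PPTS (cat.), THF/H2O (20:1), 23 °C
Reagents that add atoms: none
Why: Acid hydrolyses the cyclic enol ether to the δ-hydroxy ketone, which is drained from its hemiketal equilibrium by condensation with the sulfonyl hydrazide; no stereocentre is touched.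

Step 13
Reactants: 19 trisylhydrazone; 20 vinyl bromide
Product: 23 (4S,5S,6R,8S,9S,10R)-6-(tert-butyldimethylsilyloxy)labda-13(16),14-diene-8,18-diol, via alkenyllithium 21 (not isolated), via alkenylzinc 22 (not isolated)
Conditions: n-BuLi (4.5 equiv), THF, −78 → 0 °C; ZnCl2, −78 °C; then 20, Pd(PPh3)4 (cat.), 23 °C
Reagents that add atoms: none
Why: In the Shapiro reaction the hydrazone dianion forms by kinetic deprotonation of the methyl group and loses sulfinate and N2 to give the 2-lithio-1-alkene, and transmetalation to zinc followed by Negishi coupling builds the 2-substituted buta-1,3-diene without affecting the lithium alkoxides or the silyl ether.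

Step 14
Reactants: 23 (4S,5S,6R,8S,9S,10R)-6-(tert-butyldimethylsilyloxy)labda-13(16),14-diene-8,18-diol
Product: 24 18-acetate of 23
Conditions: Ac2O, pyridine, DMAP (cat.), CH2Cl2, 0 °C
Reagents that add atoms: acetic anhydride, CC(=O)OC(C)=O
Why: Acylation should occur only at the primary C18 hydroxyl, because the tertiary C8 hydroxyl is unreactive under these conditions and C6 is still silylated.

Step 15
Reactants: 24 18-acetate of 23
Product: 25 (4S,5S,6R,8S,9S,10R)-18-acetoxylabda-13(16),14-diene-6,8-diol (target, ent-labdane series)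
Conditions: HF·pyridine, pyridine, THF, 0 → 23 °C
Reagents that add atoms: none
Why: Buffered HF·pyridine cleaves the secondary silyl ether under weakly acidic conditions, which avoids a base-induced O18→O6 acetyl migration and should leave the diene and the tertiary alcohol intact.

**Compound list**

1 | geranyl acetate | CC(C)=CCC/C(C)=C/COC(C)=O | starting material
2 | (2E,6E)-8-hydroxy-3,7-dimethylocta-2,6-dien-1-yl acetate | OC/C(C)=C/CC/C(C)=C/COC(C)=O | intermediate
3 | (2E)-5-[(2R,3R)-3-(hydroxymethyl)-3-methyloxiran-2-yl]-3-methylpent-2-en-1-yl acetate | OC[C@@]1(C)O[C@@H]1CC/C(C)=C/COC(C)=O | intermediate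
4 | (2E,7S)-3,7-dimethyloct-2-ene-1,7,8-triol | OC[C@@](C)(O)CCC/C(C)=C/CO | intermediate
5 | (2E)-3-methyl-6-[(4S)-2,2,4-trimethyl-1,3-dioxolan-4-yl]hex-2-en-1-ol | CC1(C)OC[C@@](C)(O1)CCC/C(C)=C/CO | intermediate
6 | (2E)-3-methyl-6-[(4S)-2,2,4-trimethyl-1,3-dioxolan-4-yl]hex-2-enal | CC1(C)OC[C@@](C)(O1)CCC/C(C)=C/C=O | intermediate
7 | allenylboronic acid pinacol ester | C=C=CB1OC(C)(C)C(C)(C)O1 | starting material
8 | (4R,5E)-6-methyl-9-[(4S)-2,2,4-trimethyl-1,3-dioxolan-4-yl]non-5-en-1-yn-4-ol | CC1(C)OC[C@@](C)(O1)CCC/C(C)=C/[C@H](O)CC#C | intermediate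
9 | tert-butyldimethylsilyl ether of 8 | CC1(C)OC[C@@](C)(O1)CCC/C(C)=C/[C@H](O[Si](C)(C)C(C)(C)C)CC#C | intermediate
10 | methyl vinyl ketone (but-3-en-2-one) | CC(=O)C=C | starting material
11 | (E)-alkenyl(dimethyl)alane from 9 | CC1(C)OC[C@@](C)(O1)CCC/C(C)=C/[C@H](O[Si](C)(C)C(C)(C)C)C/C(C)=C/[Al](C)C | intermediate
12 | (5E,8R,9E)-8-(tert-butyldimethylsilyloxy)-6,10-dimethyl-13-[(4S)-2,2,4-trimethyl-1,3-dioxolan-4-yl]trideca-5,9-dien-2-one | CC1(C)OC[C@@](C)(O1)CCC/C(C)=C/[C@H](O[Si](C)(C)C(C)(C)C)C/C(C)=C/CCC(C)=O | intermediate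
13 | (5E,8R,9E,14S)-8-(tert-butyldimethylsilyloxy)-14,15-dihydroxy-6,10,14-trimethylpentadeca-5,9-dien-2-one | OC[C@@](C)(O)CCC/C(C)=C/[C@H](O[Si](C)(C)C(C)(C)C)C/C(C)=C/CCC(C)=O | intermediate
14 | 15-O-(p-toluenesulfonyl) derivative of 13 | Cc1ccc(cc1)S(=O)(=O)OC[C@@](C)(O)CCC/C(C)=C/[C@H](O[Si](C)(C)C(C)(C)C)C/C(C)=C/CCC(C)=O | intermediate
15 | (5E,8R,9E)-8-(tert-butyldimethylsilyloxy)-6,10-dimethyl-13-[(2S)-2-methyloxiran-2-yl]trideca-5,9-dien-2-one | C[C@@]1(CO1)CCC/C(C)=C/[C@H](O[Si](C)(C)C(C)(C)C)C/C(C)=C/CCC(C)=O | intermediate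
16 | (4S,5S,6R,8S,9S,10R)-6-(tert-butyldimethylsilyloxy)-8,13-epoxy-14,15-dinorlabd-12-en-18-ol | CC1=CC[C@H]2[C@]3(C)CCC[C@](C)(CO)[C@H]3[C@H](O[Si](C)(C)C(C)(C)C)C[C@]2(C)O1 | intermediate
17 | 2,4,6-triisopropylbenzenesulfonyl hydrazide | CC(C)c1cc(C(C)C)c(S(=O)(=O)NN)c(C(C)C)c1 | starting material
18 | (4S,5S,6R,8S,9S,10R)-6-(tert-butyldimethylsilyloxy)-8,18-dihydroxy-14,15-dinorlabdan-13-one | CC(=O)CC[C@H]1[C@]2(C)CCC[C@](C)(CO)[C@H]2[C@H](O[Si](C)(C)C(C)(C)C)C[C@]1(C)O | intermediate
19 | (E)-2,4,6-triisopropylbenzenesulfonylhydrazone of 18 | C/C(CC[C@H]1[C@]2(C)CCC[C@](C)(CO)[C@H]2[C@H](O[Si](C)(C)C(C)(C)C)C[C@]1(C)O)=N\NS(=O)(=O)c3c(C(C)C)cc(C(C)C)cc3C(C)C | intermediate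
20 | vinyl bromide | BrC=C | starting material
21 | C13 alkenyllithium (8,18-dilithium alkoxide) | [Li]C(=C)CC[C@H]1[C@]2(C)CCC[C@](C)(CO[Li])[C@H]2[C@H](O[Si](C)(C)C(C)(C)C)C[C@]1(C)O[Li] | intermediate
22 | C13 alkenylzinc chloride (8,18-dilithium alkoxide) | Cl[Zn]C(=C)CC[C@H]1[C@]2(C)CCC[C@](C)(CO[Li])[C@H]2[C@H](O[Si](C)(C)C(C)(C)C)C[C@]1(C)O[Li] | intermediate
23 | (4S,5S,6R,8S,9S,10R)-6-(tert-butyldimethylsilyloxy)labda-13(16),14-diene-8,18-diol | C=CC(=C)CC[C@H]1[C@]2(C)CCC[C@](C)(CO)[C@H]2[C@H](O[Si](C)(C)C(C)(C)C)C[C@]1(C)O | intermediate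
24 | 18-acetate of 23 | C=CC(=C)CC[C@H]1[C@]2(C)CCC[C@](C)(COC(C)=O)[C@H]2[C@H](O[Si](C)(C)C(C)(C)C)C[C@]1(C)O | intermediate
25 | (4S,5S,6R,8S,9S,10R)-18-acetoxylabda-13(16),14-diene-6,8-diol | C=CC(=C)CC[C@H]1[C@]2(C)CCC[C@](C)(COC(C)=O)[C@H]2[C@H](O)C[C@]1(C)O | target

**Step count and risks**

Total step count: 15. Longest linear sequence: 15 steps (1 → 25).

Steps most likely to fail:

1. Step 11. The activated oxirane may undergo a 1,2-hydride shift to the C18 aldehyde, the allylic C6–O bond may ionise, or the cascade may stop after ring A with proton loss from the C10 cation. The fallback sets out from 15 and changes the manifold from cationic to radical. Titanocene(III) chloride (Cp2TiCl2, Mn, THF, 23 °C) opens the oxirane homolytically to the C4 radical, which should cyclise 6-endo/6-endo through the same C6-biased chair and end by β-hydride elimination at C8, giving 6-(tert-butyldimethylsilyloxy)-18-hydroxy-14,15-dinor-ent-labd-8(17)-en-13-one F1. Mukaiyama hydration of the exocyclic alkene (Co(acac)2 cat., PhSiH3, O2, THF, 0 °C) should then give the hydroxy ketone 18, where the route is rejoined by condensation with 17 to 19. In this mode C4 and C8 rest only on steric preference (CH2O and OH equatorial), so epimers would have to be separated.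

2. Step 8. In the copper stage, methyl may transfer instead of the alkenyl group, or the enone may undergo 1,2-addition and oligomerise. The fallback sets out from 9 and replaces the conjugate addition by a cross-coupling. The same carboalumination is quenched with I2 to give the (1E,4R,5E)-1-iodo-2,6-dimethyl-9-[(4S)-2,2,4-trimethyl-1,3-dioxolan-4-yl]nona-1,5-dien-4-yl TBS ether F2. Negishi coupling with [2-(2-methyl-1,3-dioxolan-2-yl)ethyl]zinc bromide (Pd(dppf)Cl2, THF, 50 °C) should give the ethylene ketal of 12, F3. The aqueous acetic acid of step 9 then removes both ketals at once and the route is rejoined at diol 13.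

3. Step 13. The polylithiated alkenyl anion may be quenched by solvent before transmetalation, or deprotonation may leak to the C12 side and give the internal diene. The fallback sets out from 16 and uses an enol triflate instead of the hydrazone. Silylation of the primary alcohol (TBSCl, imidazole) gives the 18-O-TBS enol ether F4, and oxalic acid in wet THF opens it to the 6,18-bis-O-TBS δ-hydroxy ketone F5. KHMDS (2.2 equiv) and Comins' reagent at −78 °C should give the kinetic C13(16) enol triflate F6, the hindered tertiary alkoxide staying unsulfonylated. Stille coupling with tributyl(vinyl)stannane (Pd(PPh3)4, LiCl, THF, 60 °C) gives the 6,18-bis-O-TBS diene F7, and HF·pyridine at 0 °C removes the primary silyl ether first, rejoining the route at 23.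

**Further compounds**

F1 | step 11 | 6-(tert-butyldimethylsilyloxy)-18-hydroxy-14,15-dinor-ent-labd-8(17)-en-13-one | CC(=O)CC[C@H]1[C@]2(C)CCC[C@](C)(CO)[C@H]2[C@H](O[Si](C)(C)C(C)(C)C)CC1=C
F2 | step 8 | tert-butyl{[(1E,4R,5E)-1-iodo-2,6-dimethyl-9-[(4S)-2,2,4-trimethyl-1,3-dioxolan-4-yl]nona-1,5-dien-4-yl]oxy}dimethylsilane | CC1(C)OC[C@@](C)(O1)CCC/C(C)=C/[C@H](O[Si](C)(C)C(C)(C)C)C/C(C)=C/I
F3 | step 8 | ethylene ketal of 12 | CC1(C)OC[C@@](C)(O1)CCC/C(C)=C/[C@H](O[Si](C)(C)C(C)(C)C)C/C(C)=C/CCC2(C)OCCO2
F4 | step 13 | 18-O-tert-butyldimethylsilyl ether of 16 | CC1=CC[C@H]2[C@]3(C)CCC[C@](C)(CO[Si](C)(C)C(C)(C)C)[C@H]3[C@H](O[Si](C)(C)C(C)(C)C)C[C@]2(C)O1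
F5 | step 13 | 6,18-bis-O-tert-butyldimethylsilyl-8-hydroxy-14,15-dinor-ent-labdan-13-one | CC(=O)CC[C@H]1[C@]2(C)CCC[C@](C)(CO[Si](C)(C)C(C)(C)C)[C@H]2[C@H](O[Si](C)(C)C(C)(C)C)C[C@]1(C)O
F6 | step 13 | C13(16) enol trifluoromethanesulfonate of F5 | C=C(OS(=O)(=O)C(F)(F)F)CC[C@H]1[C@]2(C)CCC[C@](C)(CO[Si](C)(C)C(C)(C)C)[C@H]2[C@H](O[Si](C)(C)C(C)(C)C)C[C@]1(C)O
F7 | step 13 | 6,18-bis-O-tert-butyldimethylsilyl-ent-labda-13(16),14-dien-8-ol | C=CC(=C)CC[C@H]1[C@]2(C)CCC[C@](C)(CO[Si](C)(C)C(C)(C)C)[C@H]2[C@H](O[Si](C)(C)C(C)(C)C)C[C@]1(C)O
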